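## Retrosynthetic overview
1. The last step removes seven benzyl ethers. Before that, the carbocycle is closed (C4–C4a, then C3=C4) by formylating the C3 methylene and cyclodehydrating para to O-7 (Friedel–Crafts).
2. One (R)-alcohol, made from sodium danshensu, supplies both lactates: the (R)-ester on the C1 carboxyl with retention, and the (S)-ester on the C3 carboxyl by Mitsunobu inversion.
3. Key disconnection C1–C2: the β-carbon of a cinnamaldehyde, made nucleophilic as a carbene-bound homoenolate, attacks the methide carbon of an ester-bearing o-quinone methide. Both carbons are electrophilic by nature. This one step sets C1 and C2 cis.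
4. The o-quinone methide comes from an α-chloro ester, made by ortho-hydroxyalkylation of 2-(benzyloxy)phenol with the (R)-lactate glyoxylate (C8a–C1).
5. Ring order: first a temporary seven-membered benzoxepinone lactone, opened in the same flask, then the six-membered carbocycle.

Numbering: dihydronaphthalene numbering is used. C1 = CH(CO2R), C2 = CH(aryl), C3 = C(CO2R)=, C4 = =CH, and the OH groups are on C7 and C8. Ring A is the fused catechol ring and ring B is the aryl group on C2.

Reading of the SMILES: (1S,2S), with the C1 ester and the C2 aryl cis. The lactate on the C3 carboxyl is (S) and the lactate on the C1 carboxyl is (R).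

Notation: Bn = benzyl. (R)-Lac = (2R)-3-[3,4-bis(benzyloxy)phenyl]-1-methoxy-1-oxopropan-2-yl. (S)-Lac is its (2S) mirror image.

Assumption: the (5aR,10bS) triazolium salt is taken to leave the Re face of the enal β-carbon open; its antipode is also sold and would be used if the sense of induction is the reverse.

## Route

Step 1
Reactants: 1 sodium (2R)-3-(3,4-dihydroxyphenyl)-2-hydroxypropanoate (sodium danshensu)
Product: 2 methyl (2R)-3-(3,4-dihydroxyphenyl)-2-hydroxypropanoate
Conditions: HCl (1.25 M in MeOH, 3 equiv), MeOH, 40 °C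
Reagents that add atoms: methanol, CO
Why: Fischer esterification of the liberated acid; no bond at the stereocentre is touched, so (R) is kept.

Step 2
Reactants: 2 methyl (2R)-3-(3,4-dihydroxyphenyl)-2-hydroxypropanoate
Product: 3 methyl (2R)-3-[3,4-bis(benzyloxy)phenyl]-2-hydroxypropanoate
Conditions: BnBr (2.2 equiv), K2CO3 (2.5 equiv), acetone, reflux
Reagents that add atoms: benzyl bromide, BrCc1ccccc1
Why: Williamson ether synthesis in which K2CO3 deprotonates only the two phenols, leaves the secondary alcohol alone and does not enolise the α-hydroxy ester.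

Step 3
Reactants: 3 methyl (2R)-3-[3,4-bis(benzyloxy)phenyl]-2-hydroxypropanoate; 4 glyoxylic acid monohydrate
Product: 5 (R)-Lac oxoacetate (the glyoxylate ester of 3)
Conditions: 4 (3 equiv), p-toluenesulfonic acid monohydrate (5 mol%), toluene, reflux, Dean–Stark
Reagents that add atoms: none
Why: Fischer esterification with azeotropic removal of water, the way glyoxylates of secondary alcohols are made on scale; the C–O bond at the stereocentre is not broken, so (R) is retained.

Step 4
Reactants: 5 (R)-Lac oxoacetate; 6 2-(benzyloxy)phenol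
Product: 7 (R)-Lac 2-[3-(benzyloxy)-2-hydroxyphenyl]-2-hydroxyacetate (both carbinol epimers)
Conditions: 6, EtMgBr (1.0 equiv), Et2O, 0 °C; solvent switch to toluene; 5, 0 °C to rt; 1 M HCl
Reagents that add atoms: none
Why: Ortho-selective Friedel–Crafts hydroxyalkylation in which the bromomagnesium phenolate holds the aldehyde in a six-membered chelate so that only the free ortho carbon (future C8a) attacks; the new carbinol centre needs no control because it becomes planar in step 7.

Step 5
Reactants: 7 (R)-Lac 2-[3-(benzyloxy)-2-hydroxyphenyl]-2-hydroxyacetate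
Product: 8 (R)-Lac 2-[3-(benzyloxy)-2-hydroxyphenyl]-2-chloroacetate (both epimers at C–Cl)
Conditions: SOCl2 (1.5 equiv), CH2Cl2, 0 °C to rt
Reagents that add atoms: thionyl chloride, O=S(Cl)Cl
Why: Deoxychlorination through the chlorosulfite, helped by the ortho hydroxyl; the acidic medium keeps the phenol protonated so that no quinone methide forms yet.

Step 6
Reactants: 9 3,4-bis(benzyloxy)benzaldehyde
Product: 10 (E)-3-[3,4-bis(benzyloxy)phenyl]prop-2-enal
Conditions: Ph3P=CHCHO (1.1 equiv), toluene, 80 °C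
Reagents that add atoms: (triphenylphosphoranylidene)acetaldehyde, O=CC=P(c1ccccc1)(c1ccccc1)c1ccccc1
Why: Wittig two-carbon homologation with a stabilised formyl ylide, which gives the E-enal.

Step 7 (key step)
Reactants: 8 (R)-Lac 2-[3-(benzyloxy)-2-hydroxyphenyl]-2-chloroacetate; 10 (E)-3-[3,4-bis(benzyloxy)phenyl]prop-2-enal
Product: 14 (3S,4S)-4-[3-(benzyloxy)-2-hydroxyphenyl]-3-[3,4-bis(benzyloxy)phenyl]-5-[(R)-Lac-oxy]-5-oxopentanoic acid, via o-quinone methide 11 (not isolated), via homoenolate 12 (not isolated), via lactone 13 (not isolated)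
Conditions: (5aR,10bS)-2-mesityl-5a,10b-dihydro-4H,6H-indeno[2,1-b][1,2,4]triazolo[4,3-d][1,4]oxazin-2-ium tetrafluoroborate (15 mol%), Cs2CO3 (2.5 equiv), 4 Å molecular sieves, THF, 0 °C to rt, 8 added over 4 h; then H2O, 0 °C, 1 h; 1 M HCl
Reagents that add atoms: water, O
Why: Proposed new method: Cs2CO3 strips HCl from 8 to give the ester-bearing o-quinone methide 11 while the triazolylidene turns 10 into the extended Breslow intermediate 12, whose nucleophilic β-carbon (a homoenolate) adds to the electrophilic methide carbon so that two innately electrophilic carbons are joined and rearomatisation drives the step; tautomerisation to the acyl azolium and capture by the phenoxide give the cis (4S,5S) lactone 13, because the indane wall leaves only the Re face of the β-carbon open and the enol O–H···O=C contact holds a compact array in which the Si face of the methide carbon is attacked and both new C–H bonds lie on one side; cold aqueous carbonate then cleaves only the strained aryl ester; no ammonium salt is present that would protonate the homoenolate; the closest known reaction type is the carbene-catalysed [4+3] annulation of enals with o-quinone methides to benzoxepinones, extended here to a methide carbon that carries an ester.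

Step 8
Reactants: 14 the pentanoic acid from step 7; 3 methyl (2R)-3-[3,4-bis(benzyloxy)phenyl]-2-hydroxypropanoate
Product: 15 1-[(R)-Lac] 5-[(S)-Lac] (2S,3S)-2-[3-(benzyloxy)-2-hydroxyphenyl]-3-[3,4-bis(benzyloxy)phenyl]pentanedioate
Conditions: PPh3 (1.3 equiv), diisopropyl azodicarboxylate (1.3 equiv), THF, 0 °C to rt
Reagents that add atoms: none
Why: Mitsunobu esterification in which SN2 displacement at the activated α-hydroxy ester carbon inverts (R) to (S); the carboxylic acid, far more acidic than the hindered phenol, is the nucleophile that reacts, and C1 is safe because the acid itself is never activated.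

Step 9
Reactants: 15 the mixed (R)-Lac/(S)-Lac pentanedioate
Product: 17 3-[(S)-Lac] 1-[(R)-Lac] (1S,2S)-7-(benzyloxy)-2-[3,4-bis(benzyloxy)phenyl]-8-hydroxy-1,2-dihydronaphthalene-1,3-dicarboxylate, via formyl ester 16 (not isolated)
Conditions: TiCl4 (6 equiv), Et3N (8 equiv), HCO2Me (10 equiv), CH2Cl2, −10 to 0 °C; aqueous work-up; crude in CF3CO2H/CH2Cl2 1:4, rt
Reagents that add atoms: methyl formate, COC=O
Why: Titanium-mediated crossed Claisen formylation, where soft enolisation takes the only unhindered CH2 next to an ester (C1 and the two lactate positions are hindered methines), followed by Friedel–Crafts cyclodehydration in which C4a, para to the O-7 benzyl ether, closes the six-membered ring and loss of water gives the C3=C4 enoate without touching C1 or C2.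

Step 10
Reactants: 17 the heptabenzyl ether
Product: 18 target CNP0237075.1, 3-[(2S)-3-(3,4-dihydroxyphenyl)-1-methoxy-1-oxopropan-2-yl] 1-[(2R)-3-(3,4-dihydroxyphenyl)-1-methoxy-1-oxopropan-2-yl] (1S,2S)-2-(3,4-dihydroxyphenyl)-7,8-dihydroxy-1,2-dihydronaphthalene-1,3-dicarboxylate
Conditions: BCl3 (1 M in CH2Cl2, 20 equiv), pentamethylbenzene (25 equiv), CH2Cl2, −78 °C; CHCl3/MeOH quench
Reagents that add atoms: none
Why: Lewis-acid ether cleavage with a non-basic cation scavenger removes all seven benzyl groups at −78 °C and spares the enoate, the four esters and the base-labile C1 centre, which hydrogenolysis or basic methods would endanger.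

## Compound list
1 | sodium (2R)-3-(3,4-dihydroxyphenyl)-2-hydroxypropanoate | [Na+].[O-]C(=O)[C@H](O)Cc1ccc(O)c(O)c1 | starting material
2 | methyl (2R)-3-(3,4-dihydroxyphenyl)-2-hydroxypropanoate | COC(=O)[C@H](O)Cc1ccc(O)c(O)c1 | intermediate
3 | methyl (2R)-3-[3,4-bis(benzyloxy)phenyl]-2-hydroxypropanoate | COC(=O)[C@H](O)Cc1ccc(OCc2ccccc2)c(OCc2ccccc2)c1 | intermediate
4 | glyoxylic acid monohydrate | OC(O)C(=O)O | starting material
5 | (R)-Lac oxoacetate | O=CC(=O)O[C@H](Cc1ccc(OCc2ccccc2)c(OCc2ccccc2)c1)C(=O)OC | intermediate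
6 | 2-(benzyloxy)phenol | Oc1ccccc1OCc1ccccc1 | starting material
7 | (R)-Lac 2-[3-(benzyloxy)-2-hydroxyphenyl]-2-hydroxyacetate (carbinol epimers) | OC(C(=O)O[C@H](Cc1ccc(OCc2ccccc2)c(OCc2ccccc2)c1)C(=O)OC)c1cccc(OCc2ccccc2)c1O | intermediate
8 | (R)-Lac 2-[3-(benzyloxy)-2-hydroxyphenyl]-2-chloroacetate (C–Cl epimers) | ClC(C(=O)O[C@H](Cc1ccc(OCc2ccccc2)c(OCc2ccccc2)c1)C(=O)OC)c1cccc(OCc2ccccc2)c1O | intermediate
9 | 3,4-bis(benzyloxy)benzaldehyde | O=Cc1ccc(OCc2ccccc2)c(OCc2ccccc2)c1 | starting material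
10 | (E)-3-[3,4-bis(benzyloxy)phenyl]prop-2-enal | O=C/C=C/c1ccc(OCc2ccccc2)c(OCc2ccccc2)c1 | intermediate
11 | (R)-Lac (2E)-[5-(benzyloxy)-6-oxocyclohexa-2,4-dien-1-ylidene]acetate (o-quinone methide) | COC(=O)[C@@H](Cc1ccc(OCc2ccccc2)c(OCc2ccccc2)c1)OC(=O)/C=C1\C=CC=C(OCc2ccccc2)C1=O | intermediate
12 | extended Breslow intermediate (homoenolate) from 10 and the (5aR,10bS) triazolylidene | OC(/C=C/c1ccc(OCc2ccccc2)c(OCc2ccccc2)c1)=C1N(c2c(C)cc(C)cc2C)N=C2CO[C@@H]3Cc4ccccc4[C@@H]3N12 | intermediate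
13 | (R)-Lac (4S,5S)-9-(benzyloxy)-4-[3,4-bis(benzyloxy)phenyl]-2-oxo-2,3,4,5-tetrahydro-1-benzoxepine-5-carboxylate | O=C1C[C@H](c2ccc(OCc3ccccc3)c(OCc3ccccc3)c2)[C@H](C(=O)O[C@H](Cc2ccc(OCc3ccccc3)c(OCc3ccccc3)c2)C(=O)OC)c2cccc(OCc3ccccc3)c2O1 | intermediate
14 | (3S,4S)-4-[3-(benzyloxy)-2-hydroxyphenyl]-3-[3,4-bis(benzyloxy)phenyl]-5-[(R)-Lac-oxy]-5-oxopentanoic acid | OC(=O)C[C@H](c1ccc(OCc2ccccc2)c(OCc2ccccc2)c1)[C@H](C(=O)O[C@H](Cc1ccc(OCc2ccccc2)c(OCc2ccccc2)c1)C(=O)OC)c1cccc(OCc2ccccc2)c1O | intermediate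
15 | 1-[(R)-Lac] 5-[(S)-Lac] (2S,3S)-2-[3-(benzyloxy)-2-hydroxyphenyl]-3-[3,4-bis(benzyloxy)phenyl]pentanedioate | COC(=O)[C@H](Cc1ccc(OCc2ccccc2)c(OCc2ccccc2)c1)OC(=O)C[C@H](c1ccc(OCc2ccccc2)c(OCc2ccccc2)c1)[C@H](C(=O)O[C@H](Cc1ccc(OCc2ccccc2)c(OCc2ccccc2)c1)C(=O)OC)c1cccc(OCc2ccccc2)c1O | intermediate
16 | C3-formyl derivative of 15 (C3 epimers and enol; C1 and C2 unchanged) | COC(=O)[C@H](Cc1ccc(OCc2ccccc2)c(OCc2ccccc2)c1)OC(=O)C(C=O)[C@H](c1ccc(OCc2ccccc2)c(OCc2ccccc2)c1)[C@H](C(=O)O[C@H](Cc1ccc(OCc2ccccc2)c(OCc2ccccc2)c1)C(=O)OC)c1cccc(OCc2ccccc2)c1O | intermediate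
17 | heptabenzyl ether of the target, (1S,2S), free OH at C8 | COC(=O)[C@H](Cc1ccc(OCc2ccccc2)c(OCc2ccccc2)c1)OC(=O)C1=Cc2ccc(OCc3ccccc3)c(O)c2[C@@H](C(=O)O[C@H](Cc2ccc(OCc3ccccc3)c(OCc3ccccc3)c2)C(=O)OC)[C@H]1c1ccc(OCc2ccccc2)c(OCc2ccccc2)c1 | intermediate
18 | CNP0237075.1 | COC(=O)[C@H](Cc1ccc(O)c(O)c1)OC(=O)C1=Cc2ccc(O)c(O)c2[C@@H](C(=O)O[C@H](Cc2ccc(O)c(O)c2)C(=O)OC)[C@H]1c1ccc(O)c(O)c1 | target

## Step count and risks
Total steps: 10. Longest linear sequence: 9 (steps 1, 2, 3, 4, 5, 7, 8, 9, 10, starting from 1).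

**Step 7.** The ester-bearing quinone methide may alkylate the carbene or oligomerise. β-Protonation of the homoenolate would divert to a [4+2] product. The cis ratio is unproven, and C1 could epimerise on carbonate.

The fallback sets out from 7 and comes back at 14. MnO2 in CH2Cl2 oxidises 7 to the aryl glyoxylate (R)-Lac 2-[3-(benzyloxy)-2-hydroxyphenyl]-2-oxoacetate F1. The same carbene and 10 then add the homoenolate to the ketone carbonyl, which is the established enal/α-ketoester annulation. This gives the butyrolactone (R)-Lac (3R)-2-[3-(benzyloxy)-2-hydroxyphenyl]-3-[3,4-bis(benzyloxy)phenyl]-5-oxooxolane-2-carboxylate F2, with C2 again under catalyst control. SmI2 in THF/t-BuOH cleaves the benzylic C–O bond next to the ester, which frees the C3-side acid. Protonation of the samarium enolate then sets C1 and delivers 14.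

**Step 9.** TiCl4/Et3N may also enolise C1 or a lactate methine and cause epimerisation, or it may strip a chelated benzyl ether. The formyl group could also close onto ring B to give an indene.

The fallback sets out from 13, isolated before the water is added in step 7, and comes back at 17.
- EtSH/Et3N opens 13 to the thioester (R)-Lac (2S,3S)-2-[3-(benzyloxy)-2-hydroxyphenyl]-3-[3,4-bis(benzyloxy)phenyl]-5-(ethylsulfanyl)-5-oxopentanoate F3.
- MgBr2·OEt2, iPr2NEt and 1-formylbenzotriazole enolise only the thioester and give the formyl thioester F4.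
- CF3CO2H closes F4 to the S-ethyl dihydronaphthalene-3-carbothioate F5.
- AgNO3 with 2,6-lutidine in aqueous THF gives the (1S,2S)-dihydronaphthalene-3-carboxylic acid F6.
- Mitsunobu esterification of F6 with 3 gives 17.

**Step 5.** The α-chloro ester with a free ortho phenol may lose HCl early, form a cyclic sulfite, or lactonise to the benzofuranone.

The fallback sets out from 7 and comes back at 11, inside step 7. Boc2O (1.05 equiv) with DMAP (2 mol%) in CH2Cl2 at 0 °C masks only the phenol and gives the aryl tert-butyl carbonate of 7 F7, which is stable and can be isolated. In step 7 a catalytic base then starts an O-to-O Boc transfer to the carbinol oxygen. The freed phenoxide expels tert-butyl carbonate to release 11, and the tert-butoxide that forms carries the chain, so no halide and no stoichiometric base are needed.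

## Further compounds
F1 | step 7 | (R)-Lac 2-[3-(benzyloxy)-2-hydroxyphenyl]-2-oxoacetate | O=C(C(=O)O[C@H](Cc1ccc(OCc2ccccc2)c(OCc2ccccc2)c1)C(=O)OC)c1cccc(OCc2ccccc2)c1O
F2 | step 7 | (R)-Lac (3R)-2-[3-(benzyloxy)-2-hydroxyphenyl]-3-[3,4-bis(benzyloxy)phenyl]-5-oxooxolane-2-carboxylate (either configuration at C2 of the oxolane) | O=C1C[C@H](c2ccc(OCc3ccccc3)c(OCc3ccccc3)c2)C(O1)(C(=O)O[C@H](Cc1ccc(OCc2ccccc2)c(OCc2ccccc2)c1)C(=O)OC)c1cccc(OCc2ccccc2)c1O
F3 | step 9 | (R)-Lac (2S,3S)-2-[3-(benzyloxy)-2-hydroxyphenyl]-3-[3,4-bis(benzyloxy)phenyl]-5-(ethylsulfanyl)-5-oxopentanoate | CCSC(=O)C[C@H](c1ccc(OCc2ccccc2)c(OCc2ccccc2)c1)[C@H](C(=O)O[C@H](Cc1ccc(OCc2ccccc2)c(OCc2ccccc2)c1)C(=O)OC)c1cccc(OCc2ccccc2)c1O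
F4 | step 9 | formyl thioester (C3-formyl derivative of F3, C3 epimers and enol) | CCSC(=O)C(C=O)[C@H](c1ccc(OCc2ccccc2)c(OCc2ccccc2)c1)[C@H](C(=O)O[C@H](Cc1ccc(OCc2ccccc2)c(OCc2ccccc2)c1)C(=O)OC)c1cccc(OCc2ccccc2)c1O
F5 | step 9 | (R)-Lac (1S,2S)-7-(benzyloxy)-2-[3,4-bis(benzyloxy)phenyl]-3-[(ethylsulfanyl)carbonyl]-8-hydroxy-1,2-dihydronaphthalene-1-carboxylate | CCSC(=O)C1=Cc2ccc(OCc3ccccc3)c(O)c2[C@@H](C(=O)O[C@H](Cc2ccc(OCc3ccccc3)c(OCc3ccccc3)c2)C(=O)OC)[C@H]1c1ccc(OCc2ccccc2)c(OCc2ccccc2)c1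
F6 | step 9 | (1S,2S)-7-(benzyloxy)-2-[3,4-bis(benzyloxy)phenyl]-8-hydroxy-1-[(R)-Lac-oxycarbonyl]-1,2-dihydronaphthalene-3-carboxylic acid | OC(=O)C1=Cc2ccc(OCc3ccccc3)c(O)c2[C@@H](C(=O)O[C@H](Cc2ccc(OCc3ccccc3)c(OCc3ccccc3)c2)C(=O)OC)[C@H]1c1ccc(OCc2ccccc2)c(OCc2ccccc2)c1
F7 | step 5 | (R)-Lac 2-{3-(benzyloxy)-2-[(tert-butoxycarbonyl)oxy]phenyl}-2-hydroxyacetate | OC(C(=O)O[C@H](Cc1ccc(OCc2ccccc2)c(OCc2ccccc2)c1)C(=O)OC)c1cccc(OCc2ccccc2)c1OC(=O)OC(C)(C)C
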